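The earlier runs and the new flask are calculated on assumed constants.

Substrate is left over in both earlier runs: at 10.0 h noon still holds 73.5 % and autumn 73.7 % of the charge, although autumn had 0.35 M of scavenger against noon's 0.27 M. Delta lies between those charges and gamma below them, so what I need is how far the scavenger charge stands from what the product calls on.

in all of them: substrate 0.41 M; partner 0.492 M; free catalyst 0.82 mM
- noon: scavenger 0.27 M; capture agent 8.2 mM; run made earlier
- autumn: scavenger 0.35 M; capture agent 8.2 mM; run made earlier
- delta: scavenger 0.310 M; capture agent 8.20 mM; time 20 h
- gamma: scavenger 0.200 M; capture agent 8.20 mM; time 20 h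

| run | time / h | substrate / % | product / % |
|---|---|---|---|
| noon | 1.50 | 73.6 | 25.4 |
| noon | 3.00 | 72.9 | 27.6 |
| noon | 5.00 | 72.2 | 26.9 |
| noon | 6.00 | 72.7 | 27.1 |
| noon | 8.00 | 73.3 | 26.9 |
| noon | 10.0 | 73.5 | 26.7 |
| autumn | 0.833 | 78.3 | 20.3 |
| autumn | 1.33 | 74.8 | 24.4 |
| autumn | 2.00 | 73.0 | 26.5 |
| autumn | 4.00 | 72.9 | 26.9 |
| autumn | 6.00 | 72.8 | 26.7 |
| autumn | 10.0 | 73.7 | 26.7 |

(readings scatter by 0.3 percentage points)

1. part of the substrate that has reacted at the end, delta
2. part of the substrate that has reacted at the end, gamma
3. what raising the concentration of scavenger from its lowest to its highest value here does to the part of the substrate that has reacted (changes below 5 percentage points count as none) (no change / it rises / it falls)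



I read the plateau as the mean of the two product readings at 6.00 h, and I replace the rising curve by its mean slope up to autumn's first reading:

plateau fraction of the substrate charge = 26.9 %

mean rate = 20.3 % / 0.833 h = 0.244 /h

Assuming one scavenger per product, that gives a ladder, fastest rung first:

fill of the plateau = 1.10 h

drain of the scavenger, gamma = 2.00 h

drain of the scavenger, delta = 3.10 h

asked time = 20 h

The mean flatters the curve, since autumn reaches 26.5 % only at 2.00 h, but the rate cancels in the ratio of fill to drain. That ratio is the scavenger demand, the fraction of a scavenger charge that the plateau product draws: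

demand, gamma = 26.9 % × 0.41 M / 0.200 M = 55.1 %

Gamma's demand stands below its whole charge, so on this reckoning scavenger is not the limiting reagent in gamma, and delta's demand is lower still, at 35.6 %.

The forecast gives 27 % for delta, 27 % for gamma and no change, on the ground that “scavenger is not what limits the extent here”.

    catalyst intermediate D → free catalyst + product (k = 5.30 /min)
    catalyst intermediate C → catalyst intermediate D (k = 23.0 /min)
    substrate + released group ⇌ idle adduct, settled at all times (K = 4.50 /M)
    catalyst intermediate B ⇌ released group + catalyst intermediate C (K = 0.370 M, k = 2100 /min)
    catalyst intermediate A + capture agent → trapped intermediate (k = 10.0 /M/min)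
    substrate + free catalyst → catalyst intermediate A (k = 53.0 /M/min)
    partner → decomposed reagent (k = 0.0130 /min)
    scavenger + released group → scavenged by-product (k = 1.90 /M/min)
    partner + catalyst intermediate A → catalyst intermediate B (k = 45.0 /M/min)

The flask gives 27.0 % for delta and 27.0 % for gamma, so the trend is no change, a change of 0.013 percentage points. Gamma ends with 45.1 % of its scavenger free, where its demand of 55.1 % leaves 44.9 %. A neighbour flask, the same as delta but with 0.0033 M of free catalyst, ends with product at 75.4 % of the substrate charge, and the same reckoning puts its demand at 99.7 % of the scavenger charge; that neighbour holds 0.402 % of its scavenger free after 20.0 h.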